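The flask is to be reckoned on a clock read off the two runs, not on a fitted rate constant.

all flasks: Lx 0.45 M; Gu 0.45 M; Rx 16 mM
- green: Ek 0.68 M; Aj 9 mM; run made earlier
- amber: Ek 2.7 M; Aj 9 mM; run made earlier
- flask: Ek 1.35 M; Aj 9.0 mM; time 5.0 d

| run | time / d | Kj / % | Eb / % |
|---|---|---|---|
| green | 0.417 | 2 | 0 |
| green | 0.625 | 1 | 5 |
| green | 1.04 | 13 | 4 |
| green | 1.67 | 26 | 12 |
| green | 3.00 | 38 | 15 |
| green | 5.00 | 47 | 19 |
| amber | 0.417 | 22 | 12 |
| amber | 0.625 | 42 | 21 |
| amber | 1.04 | 55 | 29 |
| amber | 1.67 | 61 | 35 |
| amber | 3.00 | 62 | 38 |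
| amber | 5.00 | 60 | 38 |

(readings scatter by 2 percentage points)

- excess of Kj over Eb in the product at 12 h
- excess of Kj over Eb in the product at 5.0 d
- part of the Lx and Gu charged together that has reacted at 5.0 d

- Ez is single-handed; Lx and Gu are mirror images of each other, charged as a racemate, each of them at the stated concentration
- the numbers in the tables scatter by 2 percentage points (one standard deviation)
- an excess is below zero if the other one leads

Green needs 1.67 d to turn 38.0% of Lx and Gu into product, and amber needs 0.417 d for 34.0%. Those times stand in the ratio 4.00, and the Ek charges in the ratio 3.97. So this one early pair of readings shows like conversion at like [Ek]·t, within the scatter. Later the rule fails: amber has 63.0% at 0.625 d, and green has 53.0% at 3.00 d, although green's [Ek]·t is the larger there. The clock is therefore trusted early and is a rough guide later. The flask's 12 h multiplied by its [Ek] and divided by green's [Ek] gives a green-equivalent time of 0.993 d. On amber's scale the same moment is 0.250 d.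

Early product in green grows by a factor 2.83 while the squared time ratio is 2.77, so readings can be scaled by the square of time. From green's reading at 1.04 d the flask has 15.5% converted at 12 h. From amber's first reading it has 12.2%. The two part, and amber's way cheats: its reading stands further along, where the square law has bent. Green's value is kept. At the late end, the flask's Ek exceeds Lx and Gu together by 0.450 M, and its amber-equivalent time, as a rough guide, is 2.50 d, past amber's 1.67 d reading of 96.0%. So conversion should come close to complete. The clock gives conversion, not excess.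

The forecast gives 41% (31% to 50%), 32% (26% to 38%) and 95% (88% to 99%), on the ground that “Racemisation competes better at low Ek, hence green's higher excess”.

The simulation gives 47.7%, 38.8% and 97.5%.

    Ek + Ez + Gu → Ez + Eb (k = 0.00297 L² mol⁻² s⁻¹)
    Ez → Wu (k = 1.03 × 10⁻⁸ s⁻¹)
    Ek + Rx → Ez + Dx (k = 1.35 × 10⁻⁶ L mol⁻¹ s⁻¹)
    2 Ez ⇌ Ul (K = 200 L mol⁻¹, k = 5.45 × 10⁻⁴ L mol⁻¹ s⁻¹)
    Ek + Ez + Lx → Ez + Kj (k = 0.00902 L² mol⁻² s⁻¹)
    Lx + Aj ⇌ Gu + Aj, rate k6*[Aj]*[Lx] forward; the back reaction follows from the equilibrium constant (k = 0.00137 L mol⁻¹ s⁻¹)

Both excesses stand above the forecast, and its conversion holds. At 0.500 d the flask has reacted 17.4%, beside the 15.5% that the green-equivalent time 0.993 d gave. For a neighbour flask with 0.81 M of Ek, the green-equivalent time of 5.0 d is 5.96 d, as a rough guide, past green's last reading of 66.0%. Ek, here the limiting reagent, allows 90.0%, so conversion should fall between the two. That neighbour flask gives 74.1%.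

Readings and results are calculated for substances that don't exist; the scatter is artificial.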